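Instead of acylating a phenol with a di-ortho-substituted benzoic acid, the route sets the ester link while its acyl part is still a slim alkynoyl chain and assembles ring A afterwards. The feature used is the ring A pattern. Neighbouring C1 (carrying the ester carbonyl) and C6 (carrying pentyl) are the two sp carbons of an oct-2-ynoate. C2–C5, oxygenated at C2 and C4, are a 1,1,3-trioxygenated butadiene. One thermal (4+2) cycloaddition makes C1–C2 and C5–C6; methanol loss then gives the arene. The precursor is a ring B benzyl salicylate with the oct-2-ynoyl group on O4 and a silyl group on O2, four steps from divarinol.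

Key step: step 7

Remark: the target has no stereocentre, so no step has to control configuration. Ring A is the 2,4-dihydroxy-6-pentylbenzoyl unit and ring B the 2-hydroxy-6-propylbenzoic acid unit. Each ring is numbered from the carbon that bears its carboxyl carbon (C1), and oxygens take the number of their ring carbon (O2, O4).

Step 1
Reactants: 1 5-propylbenzene-1,3-diol (divarinol)
Product: 2 2,4-dihydroxy-6-propylbenzoic acid
Conditions: MeOMgOCO2Me (2 M in DMF, 4 equiv), 120 °C; then cold 2 M HCl
Reagents that add atoms: methoxymagnesium methyl carbonate, CO[Mg]OC(=O)OC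
Why: Kolbe–Schmitt-type carboxylation: the magnesium phenoxide delivers CO2 to C4 of 1, the position ortho to one hydroxyl and para to the other, and chelation of magnesium by the new salicylate pulls the reversible reaction toward the acid, as is established for 5-alkylresorcinols.

Step 2
Reactants: 2 2,4-dihydroxy-6-propylbenzoic acid
Product: 3 benzyl 2,4-dihydroxy-6-propylbenzoate
Conditions: BnBr (1.05 equiv), KHCO3 (1.2 equiv), DMF, rt
Reagents that add atoms: benzyl bromide, BrCc1ccccc1
Why: SN2 O-alkylation of the carboxylate: hydrogencarbonate deprotonates only the carboxylic acid, so both phenols stay free and the acid gains a group that leaves under neutral hydrogenolysis at the end.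

Step 3
Reactants: 3 benzyl 2,4-dihydroxy-6-propylbenzoate; 4 oct-2-ynoic acid
Product: 5 benzyl 2-hydroxy-4-(oct-2-ynoyloxy)-6-propylbenzoate
Conditions: 4 (1.05 equiv), N,N'-dicyclohexylcarbodiimide (DCC, 1.1 equiv), 4-(dimethylamino)pyridine (5 mol %), CH2Cl2, 0 °C → rt
Reagents that add atoms: none
Why: Steglich esterification: O2–H is locked in a hydrogen bond to the benzyl ester carbonyl and shielded by it, so the linear, unhindered ynoic acid is taken up by the free, more nucleophilic O4–H alone, which makes temporary O4 protection unnecessary.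

Step 4
Reactants: 5 benzyl 2-hydroxy-4-(oct-2-ynoyloxy)-6-propylbenzoate
Product: 6 benzyl 2-(tert-butyldimethylsilyloxy)-4-(oct-2-ynoyloxy)-6-propylbenzoate
Conditions: TBSOTf (1.2 equiv), 2,6-lutidine (1.5 equiv), CH2Cl2, 0 °C
Reagents that add atoms: tert-butyldimethylsilyl triflate, CC(C)(C)[Si](C)(C)OS(=O)(=O)C(F)(F)F
Why: O-silylation of a phenol with a silyl triflate and a non-nucleophilic base is strong enough to break the hydrogen bond yet spares the nucleophile-sensitive aryl ynoate, and it removes the one acidic proton that would destroy the ketene acetal diene in step 7.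

Step 5
Reactants: 7 1,1-dimethoxyethene
Product: 8 4,4-dimethoxybut-3-en-2-one
Conditions: AcCl (1 equiv), 7 (2.1 equiv), Et2O, 0 °C → reflux; distil
Reagents that add atoms: acetyl chloride, CC(=O)Cl
Why: C-acylation of a ketene acetal: the nucleophilic CH2 attacks the acid chloride and proton loss restores the push–pull alkene, while the HCl is consumed by a second equivalent of 7, which falls apart into methyl acetate and chloromethane, so no amine that could turn acetyl chloride into ketene is needed.

Step 6
Reactants: 8 4,4-dimethoxybut-3-en-2-one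
Product: 9 1,1-dimethoxy-3-(trimethylsilyloxy)buta-1,3-diene
Conditions: TMSCl (1.5 equiv), Et3N (2 equiv), ZnCl2 (3 mol %), toluene, 40 °C; filter, distil
Reagents that add atoms: chlorotrimethylsilane, C[Si](C)(C)Cl
Why: Silyl enol ether formation by soft enolization: only the acetyl methyl group can enolize, so O-silylation gives the cross-conjugated 2-silyloxydiene as the single regioisomer, which is distilled and kept free of acid and moisture.

Step 7
Reactants: 6 benzyl 2-(tert-butyldimethylsilyloxy)-4-(oct-2-ynoyloxy)-6-propylbenzoate; 9 1,1-dimethoxy-3-(trimethylsilyloxy)buta-1,3-diene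
Product: 12 benzyl 2-hydroxy-4-(4-hydroxy-2-methoxy-6-pentylbenzoyloxy)-6-propylbenzoate, via ketal cycloadduct 10 (not isolated), via bis-silyl arene 11 (not isolated)
Conditions: 9 (3 equiv, in portions), toluene (2 M), 120 °C, sealed base-washed tube; evaporate; then HF·pyridine, THF, 0 °C → rt
Reagents that add atoms: none
Why: The electron-rich diene 9 and the electron-poor aryl ynoate 6 combine in a normal-demand, strongly asynchronous Diels–Alder reaction in which the CH2 terminus of 9, toward which all three oxygen donors push electron density, bonds to the pentyl-bearing β-carbon (future C5–C6 bond) and the acetal carbon closes onto the α-carbon (future C1–C2 bond). Ring A thus closes by an intermolecular (4+2) annulation of four diene carbons and two alkyne carbons, the closest known reaction type being the cycloaddition of 1,1-dialkoxy-3-silyloxybutadienes to alk-2-ynoic esters, which delivers 6-alkyl-2-alkoxy-4-hydroxybenzoates. Adduct 10 is a cyclohexa-1,4-diene whose ketal carbon and CH2 group sit para to each other, so 1,4-elimination of methanol to arene 11 is driven by aromatization, and HF then removes both silyl groups. No stereocentre is formed, since the only sp3 ring carbons of 10 each carry two identical substituents and both become planar. The selectivity needed is regiochemical and is secured by the matched polarization of the partners: the ester makes the β-carbon of 6 the electrophilic end, and an aryl ester should do so more strongly than an alkyl ester. Chemoselectivity rests on 6 having no acidic proton (O2 is silylated) and on surplus 9 taking up the liberated methanol before it can attack the aryl ester.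

Step 8
Reactants: 12 benzyl 2-hydroxy-4-(4-hydroxy-2-methoxy-6-pentylbenzoyloxy)-6-propylbenzoate
Product: 13 benzyl 4-(2,4-dihydroxy-6-pentylbenzoyloxy)-2-hydroxy-6-propylbenzoate
Conditions: BCl3 (1 M in CH2Cl2, 4 equiv), C6HMe5 (2 equiv), CH2Cl2, −78 → 0 °C; then ice-water
Reagents that add atoms: none
Why: Chelation-directed aryl methyl ether cleavage: boron bridges the depside carbonyl oxygen and the ortho methoxy oxygen of ring A, chloride removes the activated methyl group by SN2 attack, the hindered aryl ester is left alone at low temperature, pentamethylbenzene stands by for any benzyl cation, and benzyl ester lost prematurely would only anticipate step 9.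

Step 9
Reactants: 13 benzyl 4-(2,4-dihydroxy-6-pentylbenzoyloxy)-2-hydroxy-6-propylbenzoate
Product: 14 4-(2,4-dihydroxy-6-pentylbenzoyloxy)-2-hydroxy-6-propylbenzoic acid (target)
Conditions: H2 (1 atm), 10% Pd/C, EtOAc, rt
Reagents that add atoms: none
Why: Catalytic hydrogenolysis of the benzyl ester is neutral, touches neither the aryl ester nor the phenols and leaves only toluene, which suits an acid that decarboxylates easily and a depside link that hydrolyses easily.

Compound list
1 | 5-propylbenzene-1,3-diol (divarinol) | CCCc1cc(O)cc(O)c1 | starting material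
2 | 2,4-dihydroxy-6-propylbenzoic acid | CCCc1cc(O)cc(O)c1C(=O)O | intermediate
3 | benzyl 2,4-dihydroxy-6-propylbenzoate | CCCc1cc(O)cc(O)c1C(=O)OCc1ccccc1 | intermediate
4 | oct-2-ynoic acid | CCCCCC#CC(=O)O | starting material
5 | benzyl 2-hydroxy-4-(oct-2-ynoyloxy)-6-propylbenzoate | CCCCCC#CC(=O)Oc1cc(O)c(C(=O)OCc2ccccc2)c(CCC)c1 | intermediate
6 | benzyl 2-(tert-butyldimethylsilyloxy)-4-(oct-2-ynoyloxy)-6-propylbenzoate | CCCCCC#CC(=O)Oc1cc(O[Si](C)(C)C(C)(C)C)c(C(=O)OCc2ccccc2)c(CCC)c1 | intermediate
7 | 1,1-dimethoxyethene | C=C(OC)OC | starting material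
8 | 4,4-dimethoxybut-3-en-2-one | CC(=O)C=C(OC)OC | intermediate
9 | 1,1-dimethoxy-3-(trimethylsilyloxy)buta-1,3-diene | C=C(O[Si](C)(C)C)C=C(OC)OC | intermediate
10 | benzyl 2-(tert-butyldimethylsilyloxy)-4-{[6,6-dimethoxy-2-pentyl-4-(trimethylsilyloxy)cyclohexa-1,4-dien-1-yl]carbonyloxy}-6-propylbenzoate (ketal cycloadduct, not isolated) | CCCCCC1=C(C(=O)Oc2cc(O[Si](C)(C)C(C)(C)C)c(C(=O)OCc3ccccc3)c(CCC)c2)C(OC)(OC)C=C(O[Si](C)(C)C)C1 | intermediate
11 | benzyl 2-(tert-butyldimethylsilyloxy)-4-[2-methoxy-6-pentyl-4-(trimethylsilyloxy)benzoyloxy]-6-propylbenzoate (bis-silyl arene, not isolated) | CCCCCc1cc(O[Si](C)(C)C)cc(OC)c1C(=O)Oc1cc(O[Si](C)(C)C(C)(C)C)c(C(=O)OCc2ccccc2)c(CCC)c1 | intermediate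
12 | benzyl 2-hydroxy-4-(4-hydroxy-2-methoxy-6-pentylbenzoyloxy)-6-propylbenzoate | CCCCCc1cc(O)cc(OC)c1C(=O)Oc1cc(O)c(C(=O)OCc2ccccc2)c(CCC)c1 | intermediate
13 | benzyl 4-(2,4-dihydroxy-6-pentylbenzoyloxy)-2-hydroxy-6-propylbenzoate | CCCCCc1cc(O)cc(O)c1C(=O)Oc1cc(O)c(C(=O)OCc2ccccc2)c(CCC)c1 | intermediate
14 | 4-(2,4-dihydroxy-6-pentylbenzoyloxy)-2-hydroxy-6-propylbenzoic acid (CNP0324314.0) | CCCCCc1cc(O)cc(O)c1C(=O)Oc1cc(O)c(C(=O)O)c(CCC)c1 | target

Total step count: 9.
Longest linear sequence: 7 steps (1, 2, 3, 4, 7, 8, 9). The diene branch (steps 5 and 6) joins at step 7.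

Steps most likely to fail

Step 7. Thermal decay or adventitious protonolysis of the diene may outrun its addition to the sluggish β-alkyl ynoate. The first C–C bond may also form without ring closure. The fallback brings ring A in preformed and makes the ester link last; it sets out from 3. Commercial olivetolic acid (2,4-dihydroxy-6-pentylbenzoic acid) is perbenzylated (BnBr, K2CO3, DMF) to benzyl 2,4-bis(benzyloxy)-6-pentylbenzoate F1. This is saponified (KOH, aqueous DMSO, 90 °C) to 2,4-bis(benzyloxy)-6-pentylbenzoic acid F2. F2 and 3 are condensed with (CF3CO)2O in toluene at rt, a method that tolerates di-ortho-substituted acids and again acylates only O4. The product should be benzyl 4-[2,4-bis(benzyloxy)-6-pentylbenzoyloxy]-2-hydroxy-6-propylbenzoate F3. Hydrogenolysis of its three benzyl groups (H2, Pd/C, EtOAc) comes back to the route at 14.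

Step 8. Lewis-acid scission of the depside link, incomplete demethylation, or early loss of the benzyl ester with benzyl transfer onto ring A may occur. The fallback never makes a methyl ether; it sets out from 6. Dimedone is bis-silylated (TMSOTf, Et3N, Et2O, 0 °C) to 5,5-dimethyl-1,3-bis(trimethylsilyloxy)cyclohexa-1,3-diene F4. Its unsubstituted CH terminus is the nucleophilic end and bonds to the pentyl-bearing carbon of 6. Heating with 6 (xylene, 140–150 °C) should give the racemic bicyclo[2.2.2]octadiene adduct F5. Under the same conditions F5 expels 2-methylpropene by a retro-Diels–Alder reaction and becomes benzyl 4-[2,4-bis(trimethylsilyloxy)-6-pentylbenzoyloxy]-2-(tert-butyldimethylsilyloxy)-6-propylbenzoate F6. HF·pyridine in THF frees the three phenols and comes back to the route at 13.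

Step 1. The carboxylation is reversible and may stop at low conversion, attack C2 between the two hydroxyls, or be undone by decarboxylation during work-up. The fallback installs the carbon as an aldehyde and oxidizes it; it sets out from 1. Vilsmeier–Haack formylation (POCl3, DMF, 0 °C → rt, aqueous hydrolysis) goes para to one hydroxyl and should give 2,4-dihydroxy-6-propylbenzaldehyde F7. Pinnick oxidation (NaClO2, NaH2PO4, sulfamic acid as hypochlorite trap, aqueous DMSO, rt) comes back to the route at 2.

Further compounds
F1 | step 7 | benzyl 2,4-bis(benzyloxy)-6-pentylbenzoate | CCCCCc1cc(OCc2ccccc2)cc(OCc2ccccc2)c1C(=O)OCc1ccccc1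
F2 | step 7 | 2,4-bis(benzyloxy)-6-pentylbenzoic acid | CCCCCc1cc(OCc2ccccc2)cc(OCc2ccccc2)c1C(=O)O
F3 | step 7 | benzyl 4-[2,4-bis(benzyloxy)-6-pentylbenzoyloxy]-2-hydroxy-6-propylbenzoate | CCCCCc1cc(OCc2ccccc2)cc(OCc2ccccc2)c1C(=O)Oc1cc(O)c(C(=O)OCc2ccccc2)c(CCC)c1
F4 | step 8 | 5,5-dimethyl-1,3-bis(trimethylsilyloxy)cyclohexa-1,3-diene | CC1(C)CC(O[Si](C)(C)C)=CC(O[Si](C)(C)C)=C1
F5 | step 8 | bicyclo[2.2.2]octa-2,5-diene adduct of 6 and F4 (racemic, transient) | CCCCCC1=C(C(=O)Oc2cc(O[Si](C)(C)C(C)(C)C)c(C(=O)OCc3ccccc3)c(CCC)c2)C2(O[Si](C)(C)C)C=C(O[Si](C)(C)C)C1C(C)(C)C2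
F6 | step 8 | benzyl 4-[2,4-bis(trimethylsilyloxy)-6-pentylbenzoyloxy]-2-(tert-butyldimethylsilyloxy)-6-propylbenzoate | CCCCCc1cc(O[Si](C)(C)C)cc(O[Si](C)(C)C)c1C(=O)Oc1cc(O[Si](C)(C)C(C)(C)C)c(C(=O)OCc2ccccc2)c(CCC)c1
F7 | step 1 | 2,4-dihydroxy-6-propylbenzaldehyde | CCCc1cc(O)cc(O)c1C=O
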